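Two questions stood before me: when target peaks in the asked flask, and how high.

| setting | maple | birch | flask |
|---|---|---|---|
| starting material | 10 mM | 20 mM | 10 mM |
| reagent | 12 mM | 12 mM | 12.0 mM |
| scavenger | 15 mM | 15 mM | 15.0 mM |
| remark | the very flask that is asked about, followed so far | run made earlier |  |
| time |  |  | 3.0 d |

| run | time / h | target / % |
|---|---|---|
| maple | 6.00 | 27 |
| maple | 8.00 | 29 |
| maple | 15.0 | 39 |
| maple | 25.0 | 41 |
| maple | 40.0 | 33 |
| birch | 6.00 | 23 |
| birch | 10.0 | 26 |
| birch | 15.0 | 31 |
| birch | 30.0 | 27 |
| birch | 48.0 | 19 |

(scatter of a reading: 2 percentage points)

- time up to 3.0 d at which target stands highest
- the amount of target, in percent of the starting material charged, at that time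

- the analysis behind the earlier runs scatters by 2 percentage points, standard deviation

The asked flask has the charge of maple, so the maple readings were its own. But a top can be a mere shortage, so I counted turnovers first, assuming one reagent per target. The turnover allowance, charged [reagent] over charged [starting material], was 1.20. Maple read at most 41%, less than that allowance, then fell to 33%. Birch, with an allowance of 0.600, also topped lower, at 31%. So I read the top straight from maple: near 25.0 h, about 41%, with a scatter of 2 percentage points.

The forecast put it a little earlier, at 0.9 d and 42%, saying that “target is being consumed and the maximum lies inside the measured window”.

The asked flask gave 40.2% at 0.930 d.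

    scavenger + released group → scavenged by-product (k = 81.0 /M/h)
    starting material + reagent ⇌ target + released group (K = 1.80, k = 5.30 /M/h)
    starting material + released group ⇌ idle adduct, settled at all times (K = 140 /M)
    target → over-reaction product (k = 0.0300 /h)
    crystals ⇌ released group, rate k5*(cs5 - [released group]) while solid is left; crystals form when [released group] > cs5 (solubility = 2.50 mM, k = 22.0 /h)

At that time 49.8% of the asked flask's reagent was left, so by the allowance the reagent spent came to 60.3% of the starting material charged. Target stood at 40.2% and over-reaction product at 20.1%, which together make the same amount.

In a neighbour flask with 3.0 mM of reagent, the limiting reagent, the allowance was 0.300, a count of 30.0% of the starting material charged. That flask reached 13.2% of target and ended with 6.67% of target, 21.8% of over-reaction product and 71.5% of starting material.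

The earlier runs and the new flask were computed on assumed constants; noise was put on by code.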